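**Remarks on the chemistry (assumptions)**

- The stereodescriptors of the target correspond to the cis-(2S,3R) dihydrobenzofuran, acylated on O5 of natural (−)-shikimic acid; the route is planned for this isomer.
- A re-derivation of the atom mapping from oxime ether 5 to benzofuran 9 showed no structural error: the only hydrogen-bearing ortho carbon of the aryloxy ring lies next to the bromide, which leads to the 4-bromo-7-methoxy pattern that the target needs.
- The sense of induction of the hydrogenation catalyst in step 7 cannot be derived with certainty; the ligand enantiomer that gives 13 is chosen by a trial run.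
- In step 7, cod = 1,5-cyclooctadiene, SIPHOX = 7-[bis(3,5-di-tert-butylphenyl)phosphino]-7'-(4-benzyl-4,5-dihydrooxazol-2-yl)-1,1'-spirobiindane (the diastereomer with like descriptors at the spiro axis and the oxazoline centre), BArF = tetrakis[3,5-bis(trifluoromethyl)phenyl]borate.

## Structural features

The target is a 2-aryl-2,3-dihydrobenzofuran. Ring A (3,4-dihydroxyphenyl) sits on C2. The benzo ring B carries the C7 hydroxyl and, at C4, an (E)-propenoic acid chain. The dihydrofuran ring bears a C3 carboxyl group that is esterified with the C5 hydroxyl of (−)-shikimic acid, whose cyclohexene ring keeps a free carboxylic acid and the free 3,4-diol.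

The two stereocentres of the dihydrofuran, C2 (S) and C3 (R), are adjacent and cis. The three contiguous centres of the shikimate ring come unchanged from the chiral pool and are remote from them.

The cis arrangement is the less stable one. C3–H is both α to an ester carbonyl and benzylic, so a base that enolises the ester (or opens the ring by retro-oxa-Michael elimination) drains the material to the trans isomer. C2 is a benzylic ether para to a phenol and can ionise under forcing acid.

Further fragile features are the two catechol-type rings (oxidation), the allylic alcohol of the shikimate, and the single ester link between the two halves, which must survive while two other carboxyl groups are unmasked, so the route cannot end with a saponification.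

The real difficulty is therefore not the carbon skeleton. It is reaching the cis-(2S,3R) pair on a fully substituted ring B (oxygen at C7, carbon at C4) and keeping it through esterification, C4 vinylation and deprotection.

The key step exploits the array O1–C7a–C3a–C3 with C2 bonded to both O1 and C3. Written as an O-aryl oxime ether of a β-keto ester, this array has the aryl–O1 bond present from the start and lets C3–C3a and O1–C2 be made in one operation. The C7 oxygen blocks the second ortho position and a bromide marks C4.

## Logic of the disconnections

**20 ⇒ 19.** The bonds cut are the three phenolic O–CH2 acetal bonds, the two ketal C–O bonds on the shikimate diol and the two ester O–C(CH3)3 bonds. All six masks leave under one acid treatment, so no base is needed at the end and C3 is not endangered. The gain is that every hydroxyl and carboxyl group is masked in the preceding steps. The demand is an acid strong enough for tert-butyl esters but applied cold and briefly, so that C2 does not ionise and the ester between the two halves stays.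

**19 ⇒ 17 + 18.** The bond cut is C4–vinyl carbon. The acrylate cannot be carried through step 7, where it would be reduced, whereas a bromide can. The cut removes a three-carbon chain and gives commercial 18. The demand is a cross-coupling whose base is too weak to enolise C3.

**17 ⇒ 13 + 16.** The bond cut is the acyl–O5 ester bond. This separates the dihydrobenzofuran acid from the chiral-pool unit, so that each half is simple. The demand is an acyl activation that does not enolise C3 and still acylates a hindered secondary alcohol. A useful side effect is that coupling to enantiopure 16 turns any minor enantiomer of 13 into a separable diastereomer.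

**16 ⇒ 15 ⇒ 14.** The bonds cut are the ester O–C(CH3)3 bond and then the two ketal C–O bonds. Both masks are acid-labile and match the final step. The demand is selectivity for the cis-3,4-diol over the C5 hydroxyl and for the carboxyl over that hydroxyl.

**13 ⇒ 12.** The bonds cut are C2–H and C3–H. This erases both stereocentres at once and leaves a flat benzofuran acid, so no earlier intermediate carries stereochemistry. The demand is a syn, face-selective hydrogenation of a tetrasubstituted heteroaromatic double bond that spares the C–Br bond. It is placed at the free-acid stage because the carboxylate can steer the catalyst, protects C3 from enolisation, and the shikimate alkene is not yet present.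

**12 ⇒ 11 ⇒ 10 ⇒ 9.** These are functional-group changes: the acid returns to the ethyl ester and the three O–CH2OCH3 groups return to O–CH3. The key step needs acid-proof masks and the endgame needs acid-labile ones, so the exchange is placed on the robust aromatic benzofuran, where BBr3 and hot hydroxide can do no harm. A precursor carrying acetal groups from the start would save these steps only if the shift were run without acid, and would cost more steps in making non-commercial pieces. The precursor therefore keeps methyl ethers and an ethyl ester. The demand is that BBr3 cleaves three ethers while the flanked ester is spared or, if cleaved, converges on 12.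

**9 ⇒ 5 (key).** The bonds cut are C3–C3a and O1–C2. The aryl–O1 bond stays, so ring B comes as a catalogue phenol with its oxygen and bromide already in place, and the only open ortho position decides the regiochemistry. The gain is the complete tetrasubstituted core, with all carbons at the right oxidation level, from two pieces. The demand is that all substituents tolerate acid and that the shift goes to the hydrogen-bearing ortho carbon.

**5 ⇒ 3 + 4.** The bond cut is C=N. This is a plain condensation and 4 is commercial. The demand is reaction at the ketone and not at the ester, under conditions mild enough that 5 can be isolated.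

**3 ⇒ 1 (through 2).** The bond cut is O–N. Electrophilic amination of the phenoxide puts nitrogen on the oxygen that becomes O1. The demand is an NH2 donor that can be stored and handled safely, which is why a crystalline O-aryl hydroxylamine reagent is used and not a sulfonylhydroxylamine that must be made fresh.

## Other disconnections considered

**Alternative 1:**
- **Cut.** It runs through ring B: C3a–C7a, C6–C7 and the C7–O bond are removed. This unravels ring B into a 2,3-disubstituted furan and a terminal alkynyl ether joined by the C3–C2–O1 chain (open-chain precursor A1).
- **Forward key step.** (Ph3P)AuNTf2 (monovalent gold) would activate the alkyne of A1 toward attack by the substituted furan carbon. The furan would open and reclose as a benzene ring, so that ring B and the dihydrofuran ring appear together and the furan oxygen ends as the C7 hydroxyl of phenol A2.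
- **In its favour.** C2 and C3 are set in an acyclic chain before any ring exists. C3 carries a silyloxymethyl group and not an ester during ring formation, so the cis pair cannot epimerise in the key step. The conditions are neutral, the tether fixes the substitution pattern of ring B, and the C7 hydroxyl emerges free and distinct from the ring A oxygens.
- **Against it here.** A2 is at the wrong oxidation level at two carbons. The C3 hydroxymethyl group must be raised to the acid through the aldehyde level, where C3–H is at its most acidic. The C4 hydroxymethyl group must be oxidised and olefinated. Terminal alkynyl ethers are laborious to make and acid-sensitive, and the stereo-defined chain of A1 needs its own asymmetric carbon–carbon bond construction.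
- **Comparison.** On structure it is the equal of the chosen plan, since both fix the 4,7-pattern of ring B unambiguously. On configurational safety during ring construction it is the better, since the chosen plan must create cis on a finished ring by an untested hydrogenation. On mechanism both rest on a known reaction class. On step economy it is clearly the worse: the chosen plan reaches the core in three steps from two commercial pieces, while here the redox corrections alone should outnumber the whole endgame of the chosen plan.

**Alternative 2:**
- **Cut.** The O1–C2 bond, leaving the acyclic syn aldol A3, in which the C7a phenol is free and C2 carries a hydroxyl of the configuration opposite to that of the target.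
- **Forward key step.** PPh3 and diisopropyl azodicarboxylate would turn the C2 hydroxyl of A3 into an oxyphosphonium leaving group. The phenol would displace it with inversion in a 5-exo-tet closure to give the cis ring of A4, which is the fully protected target.
- **In its favour.** It is the most convergent of the four plans: every carbon, the shikimate ester and the cinnamate are in place before the ring closes, and only one acidolysis follows. The stereochemical outcome is tied to the substrate by a stereospecific substitution and not to a catalyst. On the length of the sequence after the key step it is better than the chosen plan, and it needs neither a hydrogenation nor an aryl halide.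
- **Against it here.** The carbon being substituted is benzylic to an oxygenated ring, so ionisation can compete with direct displacement even with the ring A oxygens damped as carbonates, and any ionisation leaks to the trans ring. A β-hydroxy ester under these conditions is also prone to dehydration and to retro-aldol cleavage by the basic betaine. The stereochemical problem is only moved: A3 must be made as one syn diastereomer of defined absolute configuration by an aldol reaction of a hindered, base-sensitive ester enolate, in the presence of aryl carbonates that tolerate enolate chemistry poorly.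
- **Comparison.** On structure it is the equal or the better (more convergent, later ring closure). On mechanism the chosen key step is the safer: a sigmatropic shift on an achiral aromatic precursor has no stereochemistry to lose and no elimination pathway, while here the key step carries the full stereochemical risk at the most valuable intermediate. On step economy the two are about equal if the aldol is selective, and the alternative is the worse if it is not.

**Alternative 3:**
- **Cut.** The C2–C3 bond. The precursor is the aryl diazoacetate A5, already esterified with the protected shikimate, whose ring B oxygen carries the ring A benzyl group.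
- **Forward key step.** Rh2(PTTL)4 (dirhodium tetrakis[N-phthaloyl-tert-leucinate], divalent rhodium), used as whichever enantiomer delivers the (2S,3R) ring, would turn A5 into a carbenoid that inserts into the benzylic ether C–H bond five atoms away. This forms C2–C3 and closes the dihydrofuran ring of A6, creating both stereocentres in one step. A6 is the same substance as 17, so steps 11 and 12 would follow unchanged.
- **In its favour.** It is the better of the chosen plan on three points. Cis-selective, enantioselective carbenoid insertion to this ring type has closer precedent than the hydrogenation of step 7. No strongly acidic step occurs, so acetal groups can be carried from the beginning and the exchange of steps 4 and 5 falls away. The ester to the shikimate is formed on an acid that has no stereocentre yet, so the risk of step 10 disappears.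
- **Against it here.** The chiral ester and the chiral catalyst may be mismatched, and the known cis preference refers to small achiral esters. Diazo transfer must take place at a carbon flanked by two ortho substituents. The carbenoid has competing paths: oxonium ylide formation at the ether oxygen with a 1,2-shift, cyclopropanation of the shikimate alkene, and insertion next to the acetal oxygens. A ring B piece with a two-carbon acid chain between bromide and oxygen is not a catalogue item, whereas the chosen plan takes ring B from a commercial phenol.
- **Comparison.** On structure the two are equal, since they converge on the same late intermediate. On mechanism each concentrates its risk in one catalytic stereo-defining step, with the better precedent on the side of the alternative. On step economy they are about equal, the saved protecting-group exchange being offset by the longer preparation of the diazo precursor.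

Key step: step 3

## Route

**Step 1**
Reactants: 1 5-bromo-2-methoxyphenol
Product: 3 O-(5-bromo-2-methoxyphenyl)hydroxylamine, via potassium 5-bromo-2-methoxyphenoxide 2 (not isolated)
Conditions: KOt-Bu (1.0 equiv), DMF, 0 °C; then O-(2,4-dinitrophenyl)hydroxylamine (1.1 equiv), 0 °C → rt
Reagents that add atoms: O-(2,4-dinitrophenyl)hydroxylamine, NOc1ccc(cc1[N+](=O)[O-])[N+](=O)[O-]; potassium tert-butoxide, CC(C)(C)[O-].[K+] (potassium of intermediate 2 only)
Why: Electrophilic amination of a phenoxide: the oxygen nucleophile attacks the nitrogen of the reagent and expels the stabilised 2,4-dinitrophenoxide. The reagent is crystalline and storable, so no aminating agent has to be prepared fresh and handled as an unstable solution.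

**Step 2**
Reactants: 3 O-(5-bromo-2-methoxyphenyl)hydroxylamine; 4 ethyl 3-(3,4-dimethoxyphenyl)-3-oxopropanoate
Product: 5 ethyl 3-[(5-bromo-2-methoxyphenoxy)imino]-3-(3,4-dimethoxyphenyl)propanoate (E/Z mixture)
Conditions: AcOH (cat.), EtOH, 4 Å molecular sieves, rt
Reagents that add atoms: none
Why: Oxime ether condensation: the nitrogen adds to the ketone carbonyl, which is far more electrophilic than the ester, and water is removed by the sieves. Weak acid at room temperature should stop at the oxime ether, and both geometric isomers serve in step 3.

**Step 3**
Reactants: 5 ethyl 3-[(5-bromo-2-methoxyphenoxy)imino]-3-(3,4-dimethoxyphenyl)propanoate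
Product: 9 ethyl 4-bromo-2-(3,4-dimethoxyphenyl)-7-methoxybenzofuran-3-carboxylate, via ene-hydroxylamine tautomer 6 (not isolated), via ortho-hydroxyaryl imino ester 7 (not isolated), via 2-amino-2,3-dihydrobenzofuran 8 (not isolated)
Conditions: MeSO3H (2 equiv), dry THF, 60 °C
Reagents that add atoms: none
Why: Acid shifts oxime ether 5 (either geometry) to the ester-conjugated ene-hydroxylamine 6, whose N–O bond is weak; a [3,3]-sigmatropic shift then joins the former methylene carbon to the hydrogen-bearing ortho carbon of the aryloxy ring (C3–C3a) as N–O breaks, and tautomerisation restores the arene to give phenol–imine 7. The phenol oxygen adds to the protonated imine carbon in a 5-exo-trig closure (O1–C2) to aminal 8, and loss of ammonia, driven by aromatisation and taken up as its ammonium salt, gives 9. The closest known reaction type is the acid-promoted rearrangement of O-aryl oxime ethers to benzofurans, the oxygen counterpart of the Fischer indole synthesis, which is established for β-keto ester oxime ethers leading to benzofuran-3-carboxylates. No stereocentre is formed, so no stereocontrol is required. The selectivity needed is regiochemical on two counts: on ring B the C7 methoxy group occupies the second ortho position, where a shift would give a dienone that cannot aromatise, so productive bond formation is possible only next to the bromide; on the side chain the keto ester has a single methylene, which fixes the 2-aryl-3-ester pattern. A non-nucleophilic sulfonic acid in an aprotic solvent is chosen so that no halide or alcohol can intercept an ipso-shift adduct, and the methyl ethers, the ethyl ester and the aryl bromide are inert to it.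

**Step 4**
Reactants: 9 ethyl 4-bromo-2-(3,4-dimethoxyphenyl)-7-methoxybenzofuran-3-carboxylate
Product: 10 ethyl 4-bromo-2-(3,4-dihydroxyphenyl)-7-hydroxybenzofuran-3-carboxylate
Conditions: BBr3 (6 equiv), CH2Cl2, −78 → 0 °C; then ice–water
Reagents that add atoms: none
Why: Lewis-acid ether cleavage: boron complexes each aryl methyl ether and bromide removes the methyl group. The flanked ethyl ester, the aryl bromide and the aromatic furan should be inert at 0 °C, and any ester that is cleaved converges on acid 12 after steps 5 and 6.

**Step 5**
Reactants: 10 ethyl 4-bromo-2-(3,4-dihydroxyphenyl)-7-hydroxybenzofuran-3-carboxylate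
Product: 11 ethyl 4-bromo-2-[3,4-bis(methoxymethoxy)phenyl]-7-(methoxymethoxy)benzofuran-3-carboxylate
Conditions: MOMCl (4.5 equiv), i-Pr2NEt (6 equiv), CH2Cl2, 0 °C → rt
Reagents that add atoms: chloromethyl methyl ether, COCCl
Why: Williamson-type O-alkylation of the three phenols by the oxocarbenium-like chloro ether. The acetals withstand hydroxide, hydrogenation, carbodiimide and palladium in the following steps and leave in the final acid treatment with the other acid-labile groups.

**Step 6**
Reactants: 11 ethyl 4-bromo-2-[3,4-bis(methoxymethoxy)phenyl]-7-(methoxymethoxy)benzofuran-3-carboxylate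
Product: 12 4-bromo-2-[3,4-bis(methoxymethoxy)phenyl]-7-(methoxymethoxy)benzofuran-3-carboxylic acid
Conditions: KOH (10 equiv), EtOH/H2O (4:1), 80 °C; then 1 M HCl to pH 3–4 at 0 °C
Reagents that add atoms: potassium hydroxide, [K+].[OH-]
Why: Saponification by acyl–oxygen cleavage. The substrate has no stereocentre and no base-labile group, so the forcing conditions that the flanked ester needs are harmless, and the brief cold acidification spares the acetals.

**Step 7**
Reactants: 12 4-bromo-2-[3,4-bis(methoxymethoxy)phenyl]-7-(methoxymethoxy)benzofuran-3-carboxylic acid
Product: 13 (2S,3R)-4-bromo-2-[3,4-bis(methoxymethoxy)phenyl]-7-(methoxymethoxy)-2,3-dihydrobenzofuran-3-carboxylic acid (cis)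
Conditions: [Ir(cod)(SIPHOX)]BArF (monovalent iridium, 2 mol %; the enantiomer that delivers the (2S,3R) acid), H2 (10 bar), Et3N (0.5 equiv), MeOH, 45 °C; then aq. citric acid
Reagents that add atoms: none
Why: Proposed new method: the carboxylate of 12 should bind iridium and hold the tetrasubstituted C2=C3 bond, which is the α,β-bond of an unsaturated acid with only weak furan aromaticity, in the chiral pocket, so that both hydrogens of the iridium dihydride add to one face and give the cis acid with C2 and C3 set together by the ligand; the closest known reaction types are the carboxylate-directed iridium-catalysed asymmetric hydrogenation of tetrasubstituted α,β-unsaturated acids with spiro phosphine–oxazoline ligands and the asymmetric hydrogenation of the C2=C3 bond of benzofurans, neither yet shown on a 2-aryl-benzofuran-3-carboxylic acid; the product is a carboxylate salt under the conditions, so C3 cannot epimerise, and the aryl bromide and the acetals should be untouched by the homogeneous catalyst.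

**Step 8**
Reactants: 14 (−)-shikimic acid
Product: 15 3,4-O-isopropylideneshikimic acid
Conditions: 2,2-dimethoxypropane (1.5 equiv), TsOH·H2O (cat.), acetone, rt
Reagents that add atoms: 2,2-dimethoxypropane, COC(C)(C)OC
Why: Acid-catalysed transketalisation under thermodynamic control: only the cis-3,4-diol forms an unstrained five-membered isopropylidene ring, so the trans-disposed C5 hydroxyl stays free. Room temperature and a short reaction time keep the conjugated acid from being esterified by the liberated methanol.

**Step 9**
Reactants: 15 3,4-O-isopropylideneshikimic acid
Product: 16 tert-butyl 3,4-O-isopropylideneshikimate (C5 hydroxyl free)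
Conditions: tert-butyl 2,2,2-trichloroacetimidate (2.5 equiv), CH2Cl2/cyclohexane, rt
Reagents that add atoms: tert-butyl 2,2,2-trichloroacetimidate, CC(C)(C)OC(=N)C(Cl)(Cl)Cl
Why: Imidate esterification: the carboxylic acid protonates the imidate and is alkylated by the resulting tert-butyl cation equivalent. Without an added Lewis acid the neutral secondary alcohol should not react, and the ketal tolerates the weakly acidic medium.

**Step 10**
Reactants: 13 (2S,3R)-4-bromo-2-[3,4-bis(methoxymethoxy)phenyl]-7-(methoxymethoxy)-2,3-dihydrobenzofuran-3-carboxylic acid; 16 tert-butyl 3,4-O-isopropylideneshikimate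
Product: 17 tert-butyl 5-O-[(2S,3R)-4-bromo-2-[3,4-bis(methoxymethoxy)phenyl]-7-(methoxymethoxy)-2,3-dihydrobenzofuran-3-carbonyl]-3,4-O-isopropylideneshikimate
Conditions: DIC (1.5 equiv), 4-(dimethylamino)pyridinium tosylate (0.5 equiv), CH2Cl2, 0 °C → rt
Reagents that add atoms: none
Why: Steglich esterification; the tosylate-buffered acyl-transfer catalyst keeps the concentration of free base low, so that C3 of the activated acid (α to the carbonyl and benzylic) should not be deprotonated. Coupling with the enantiopure alcohol turns any minor enantiomer of 13 into a separable diastereomer.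

**Step 11**
Reactants: 17 tert-butyl 5-O-[(2S,3R)-4-bromo-2-[3,4-bis(methoxymethoxy)phenyl]-7-(methoxymethoxy)-2,3-dihydrobenzofuran-3-carbonyl]-3,4-O-isopropylideneshikimate; 18 tert-butyl acrylate
Product: 19 tert-butyl 5-O-[(2S,3R)-2-[3,4-bis(methoxymethoxy)phenyl]-4-[(E)-3-tert-butoxy-3-oxoprop-1-en-1-yl]-7-(methoxymethoxy)-2,3-dihydrobenzofuran-3-carbonyl]-3,4-O-isopropylideneshikimate
Conditions: Pd2(dba)3 (zerovalent palladium, 2.5 mol %), [HP(t-Bu)3]BF4 (10 mol %), Cy2NMe (1.5 equiv), 1,4-dioxane, 40 °C
Reagents that add atoms: none
Why: Mizoroki–Heck reaction: the electron-rich, bulky phosphine allows oxidative addition of the hindered bromide near room temperature, and syn carbopalladation followed by syn β-hydride elimination gives the E-alkene. The hindered tertiary amine only takes up HBr and is too weak to enolise the C3 ester, and the trisubstituted shikimate alkene is a far poorer acceptor than the acrylate.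

**Step 12**
Reactants: 19 tert-butyl 5-O-[(2S,3R)-2-[3,4-bis(methoxymethoxy)phenyl]-4-[(E)-3-tert-butoxy-3-oxoprop-1-en-1-yl]-7-(methoxymethoxy)-2,3-dihydrobenzofuran-3-carbonyl]-3,4-O-isopropylideneshikimate
Product: 20 (3R,4R,5R)-5-{[(2S,3R)-4-[(E)-2-carboxyethenyl]-2-(3,4-dihydroxyphenyl)-7-hydroxy-2,3-dihydro-1-benzofuran-3-carbonyl]oxy}-3,4-dihydroxycyclohex-1-ene-1-carboxylic acid (target)
Conditions: TFA/CH2Cl2/H2O (10:10:1), 0 °C → rt; evaporation, reversed-phase chromatography
Reagents that add atoms: none
Why: Global acidolysis: the tert-butyl esters leave by alkyl–oxygen cleavage, and the three acetals and the ketal are hydrolysed through oxocarbenium ions that water captures. No base is present, so C3 keeps its configuration, and the electron-withdrawing C3 ester disfavours ionisation at C2, so the cis ring and the ester between the two halves should persist.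

## Compound list

1 | 5-bromo-2-methoxyphenol | COc1ccc(Br)cc1O | starting material
2 | potassium 5-bromo-2-methoxyphenoxide | COc1ccc(Br)cc1[O-].[K+] | intermediate (not isolated)
3 | O-(5-bromo-2-methoxyphenyl)hydroxylamine | COc1ccc(Br)cc1ON | intermediate
4 | ethyl 3-(3,4-dimethoxyphenyl)-3-oxopropanoate | CCOC(=O)CC(=O)c1ccc(OC)c(OC)c1 | starting material
5 | ethyl 3-[(5-bromo-2-methoxyphenoxy)imino]-3-(3,4-dimethoxyphenyl)propanoate (E/Z mixture) | CCOC(=O)CC(=NOc1cc(Br)ccc1OC)c1ccc(OC)c(OC)c1 | intermediate
6 | ethyl 3-[(5-bromo-2-methoxyphenoxy)amino]-3-(3,4-dimethoxyphenyl)prop-2-enoate (ene-hydroxylamine tautomer of 5) | CCOC(=O)C=C(NOc1cc(Br)ccc1OC)c1ccc(OC)c(OC)c1 | intermediate (not isolated)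
7 | ethyl 2-(6-bromo-2-hydroxy-3-methoxyphenyl)-3-(3,4-dimethoxyphenyl)-3-iminopropanoate | CCOC(=O)C(C(=N)c1ccc(OC)c(OC)c1)c1c(Br)ccc(OC)c1O | intermediate (not isolated)
8 | ethyl 2-amino-4-bromo-2-(3,4-dimethoxyphenyl)-7-methoxy-2,3-dihydrobenzofuran-3-carboxylate (transient diastereomer mixture) | CCOC(=O)C1c2c(Br)ccc(OC)c2OC1(N)c1ccc(OC)c(OC)c1 | intermediate (not isolated)
9 | ethyl 4-bromo-2-(3,4-dimethoxyphenyl)-7-methoxybenzofuran-3-carboxylate | CCOC(=O)c1c(-c2ccc(OC)c(OC)c2)oc2c(OC)ccc(Br)c12 | intermediate
10 | ethyl 4-bromo-2-(3,4-dihydroxyphenyl)-7-hydroxybenzofuran-3-carboxylate | CCOC(=O)c1c(-c2ccc(O)c(O)c2)oc2c(O)ccc(Br)c12 | intermediate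
11 | ethyl 4-bromo-2-[3,4-bis(methoxymethoxy)phenyl]-7-(methoxymethoxy)benzofuran-3-carboxylate | CCOC(=O)c1c(-c2ccc(OCOC)c(OCOC)c2)oc2c(OCOC)ccc(Br)c12 | intermediate
12 | 4-bromo-2-[3,4-bis(methoxymethoxy)phenyl]-7-(methoxymethoxy)benzofuran-3-carboxylic acid | OC(=O)c1c(-c2ccc(OCOC)c(OCOC)c2)oc2c(OCOC)ccc(Br)c12 | intermediate
13 | (2S,3R)-4-bromo-2-[3,4-bis(methoxymethoxy)phenyl]-7-(methoxymethoxy)-2,3-dihydrobenzofuran-3-carboxylic acid (cis) | Brc1ccc(OCOC)c2c1[C@@H](C(=O)O)[C@@H](c1ccc(OCOC)c(OCOC)c1)O2 | intermediate
14 | (−)-shikimic acid, (3R,4S,5R)-3,4,5-trihydroxycyclohex-1-ene-1-carboxylic acid | O[C@@H]1CC(C(=O)O)=C[C@@H](O)[C@H]1O | starting material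
15 | 3,4-O-isopropylideneshikimic acid (cis-fused acetonide, C5 hydroxyl free) | O[C@@H]1CC(C(=O)O)=C[C@@H](OC(C)(C)O2)[C@H]12 | intermediate
16 | tert-butyl 3,4-O-isopropylideneshikimate, tert-butyl (3aR,7R,7aS)-7-hydroxy-2,2-dimethyl-3a,6,7,7a-tetrahydro-1,3-benzodioxole-5-carboxylate | O[C@@H]1CC(C(=O)OC(C)(C)C)=C[C@@H](OC(C)(C)O2)[C@H]12 | intermediate
17 | tert-butyl 5-O-[(2S,3R)-4-bromo-2-[3,4-bis(methoxymethoxy)phenyl]-7-(methoxymethoxy)-2,3-dihydrobenzofuran-3-carbonyl]-3,4-O-isopropylideneshikimate | Brc1ccc(OCOC)c2c1[C@@H](C(=O)O[C@@H]1CC(C(=O)OC(C)(C)C)=C[C@@H](OC(C)(C)O3)[C@H]13)[C@@H](c1ccc(OCOC)c(OCOC)c1)O2 | intermediate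
18 | tert-butyl acrylate | C=CC(=O)OC(C)(C)C | starting material
19 | tert-butyl 5-O-[(2S,3R)-2-[3,4-bis(methoxymethoxy)phenyl]-4-[(E)-3-tert-butoxy-3-oxoprop-1-en-1-yl]-7-(methoxymethoxy)-2,3-dihydrobenzofuran-3-carbonyl]-3,4-O-isopropylideneshikimate | CC(C)(C)OC(=O)/C=C/c1ccc(OCOC)c2c1[C@@H](C(=O)O[C@@H]1CC(C(=O)OC(C)(C)C)=C[C@@H](OC(C)(C)O3)[C@H]13)[C@@H](c1ccc(OCOC)c(OCOC)c1)O2 | intermediate
20 | (3R,4R,5R)-5-{[(2S,3R)-4-[(E)-2-carboxyethenyl]-2-(3,4-dihydroxyphenyl)-7-hydroxy-2,3-dihydro-1-benzofuran-3-carbonyl]oxy}-3,4-dihydroxycyclohex-1-ene-1-carboxylic acid | O=C(O)/C=C/c1ccc(O)c2c1[C@@H](C(=O)O[C@@H]1CC(C(=O)O)=C[C@@H](O)[C@H]1O)[C@@H](c1ccc(O)c(O)c1)O2 | target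

## Step count and least certain steps

Total step count: 12. Longest linear sequence: 10 steps (steps 1–7 and 10–12); steps 8 and 9 form the two-step side branch to 16.

**Step 7 (the step marked as a proposed new method).** The most likely failures are lack of turnover on a hindered, tetrasubstituted, weakly aromatic double bond flanked by the C2 aryl group and the peri bromide, and insufficient facial selectivity.
Fallback with known chemistry, setting out from 12: heterogeneous syn hydrogenation (H2, 3 bar, 5% rhodium on alumina, EtOAc, rt; rhodium and not palladium, to limit hydrogenolysis of the C–Br bond) should give the racemic cis acid, that is 13 together with its enantiomer, (2R,3S)-4-bromo-2-[3,4-bis(methoxymethoxy)phenyl]-7-(methoxymethoxy)-2,3-dihydrobenzofuran-3-carboxylic acid F1. Esterification of this mixture with 16 under the conditions of step 10 would give 17 and the diastereomeric ester of the (2R,3S) acid F2, to be separated by chromatography. The route is rejoined at 17, at the cost of half the material.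

**Step 3 (key step).** The most likely failure is a partial shift onto the methoxy-bearing ortho carbon, the counterpart of the abnormal course known for ortho-methoxy aryl hydrazones in the nitrogen series, which would end in non-aromatisable material. Hydrolytic cleavage of the oxime ether by adventitious water, or heterolytic N–O cleavage without C–C bond formation under strong acid, are further possibilities.
Fallback, setting out from 5: the trigger is changed from protonation to N-acylation. Trifluoroacetic anhydride and Et3N in CH2Cl2 at 0 °C should give the N-trifluoroacetyl ene-hydroxylamine F3, which rearranges at or below room temperature as a neutral species and closes to the 2-(trifluoroacetamido)-2,3-dihydrobenzofuran F4. Treatment with TsOH or DBU then eliminates trifluoroacetamide. The route is rejoined at 9.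

**Step 10.** The most likely failure is epimerisation at C3 through enolisation or ketene formation of the activated acid, which would lead to the trans ester. Slow acylation of the hindered alcohol with rearrangement of the activated acid to the N-acylurea is a second possibility.
Fallback, setting out from 16: the acid is used as the nucleophile and never activated at carbon. Mitsunobu inversion of 16 with 4-nitrobenzoic acid (PPh3, diisopropyl azodicarboxylate, THF) gives tert-butyl 3,4-O-isopropylidene-5-O-(4-nitrobenzoyl)-5-epi-shikimate F5, and methanolysis (K2CO3, MeOH) gives tert-butyl 3,4-O-isopropylidene-5-epi-shikimate F6. A second Mitsunobu reaction of 13 with F6 then forms the ester with inversion at C5. The route is rejoined at 17.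

**Step 11.** The most likely failure is slow oxidative addition at the hindered, electron-rich bromide, so that heating is needed, at which point the amine may begin to epimerise C3; reductive loss of bromine is a second possibility.
Fallback, setting out from 13: the order of the two steps is reversed so that the coupling runs on the carboxylate, which resists enolisation. Heck reaction of 13 with 18 (Pd(OAc)2, divalent palladium, P(o-tol)3, Et3N, DMF, 90 °C) gives (2S,3R)-2-[3,4-bis(methoxymethoxy)phenyl]-4-[(E)-3-tert-butoxy-3-oxoprop-1-en-1-yl]-7-(methoxymethoxy)-2,3-dihydrobenzofuran-3-carboxylic acid F7. F7 is then esterified with 16 under the conditions of step 10. The route is rejoined at 19.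

**Step 12.** The most likely failure is that removal of all six groups needs long exposure to strong acid. That would allow ionisation at C2 with loss of the cis relation, and alkylation of the electron-rich rings by tert-butyl or methoxymethyl cations or by formaldehyde.
Fallback, setting out from 19: a two-stage route that replaces protic acidolysis by silyl transfer. TMSOTf with 2,6-lutidine and 2,2'-bipyridyl in CH2Cl2 at 0 °C, then water, should convert the tert-butyl esters and the aryl acetals into silyl derivatives that hydrolyse on work-up, leaving the 3,4-O-isopropylidene derivative of the target F8. Mild hydrolysis of the ketal (80% aq. AcOH, 40 °C) then gives 20.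

## Further compounds

F1 | step 7 | (2R,3S)-4-bromo-2-[3,4-bis(methoxymethoxy)phenyl]-7-(methoxymethoxy)-2,3-dihydrobenzofuran-3-carboxylic acid (enantiomer of 13, formed with 13 as the racemate) | Brc1ccc(OCOC)c2c1[C@H](C(=O)O)[C@H](c1ccc(OCOC)c(OCOC)c1)O2
F2 | step 7 | tert-butyl 5-O-[(2R,3S)-4-bromo-2-[3,4-bis(methoxymethoxy)phenyl]-7-(methoxymethoxy)-2,3-dihydrobenzofuran-3-carbonyl]-3,4-O-isopropylideneshikimate (diastereomer of 17) | Brc1ccc(OCOC)c2c1[C@H](C(=O)O[C@@H]1CC(C(=O)OC(C)(C)C)=C[C@@H](OC(C)(C)O3)[C@H]13)[C@H](c1ccc(OCOC)c(OCOC)c1)O2
F3 | step 3 | ethyl 3-[N-(5-bromo-2-methoxyphenoxy)-2,2,2-trifluoroacetamido]-3-(3,4-dimethoxyphenyl)prop-2-enoate | CCOC(=O)C=C(N(Oc1cc(Br)ccc1OC)C(=O)C(F)(F)F)c1ccc(OC)c(OC)c1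
F4 | step 3 | ethyl 4-bromo-2-(3,4-dimethoxyphenyl)-7-methoxy-2-(2,2,2-trifluoroacetamido)-2,3-dihydrobenzofuran-3-carboxylate (diastereomer mixture) | CCOC(=O)C1c2c(Br)ccc(OC)c2OC1(NC(=O)C(F)(F)F)c1ccc(OC)c(OC)c1
F5 | step 10 | tert-butyl 3,4-O-isopropylidene-5-O-(4-nitrobenzoyl)-5-epi-shikimate | O=C(O[C@H]1CC(C(=O)OC(C)(C)C)=C[C@@H](OC(C)(C)O2)[C@H]12)c1ccc(cc1)[N+](=O)[O-]
F6 | step 10 | tert-butyl 3,4-O-isopropylidene-5-epi-shikimate | O[C@H]1CC(C(=O)OC(C)(C)C)=C[C@@H](OC(C)(C)O2)[C@H]12
F7 | step 11 | (2S,3R)-2-[3,4-bis(methoxymethoxy)phenyl]-4-[(E)-3-tert-butoxy-3-oxoprop-1-en-1-yl]-7-(methoxymethoxy)-2,3-dihydrobenzofuran-3-carboxylic acid | CC(C)(C)OC(=O)/C=C/c1ccc(OCOC)c2c1[C@@H](C(=O)O)[C@@H](c1ccc(OCOC)c(OCOC)c1)O2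
F8 | step 12 | 3,4-O-isopropylidene derivative of 20 (phenols and both carboxylic acids free) | O=C(O)/C=C/c1ccc(O)c2c1[C@@H](C(=O)O[C@@H]1CC(C(=O)O)=C[C@@H](OC(C)(C)O3)[C@H]13)[C@@H](c1ccc(O)c(O)c1)O2
A1 | alternative 1 | open-chain furan–ynol ether: 3-[(tert-butyldimethylsilyloxy)methyl]-2-{1-[3,4-bis(methoxymethoxy)phenyl]-1-(ethynyloxy)-3-(triisopropylsilyloxy)propan-2-yl}furan, configured as in A2 | CC(C)(C)[Si](C)(C)OCc1ccoc1[C@@H](CO[Si](C(C)C)(C(C)C)C(C)C)[C@@H](c1ccc(OCOC)c(OCOC)c1)OC#C
A2 | alternative 1 | cis-(2S,3S)-2-[3,4-bis(methoxymethoxy)phenyl]-4-[(tert-butyldimethylsilyloxy)methyl]-3-[(triisopropylsilyloxy)methyl]-2,3-dihydrobenzofuran-7-ol | CC(C)(C)[Si](C)(C)OCc1ccc(O)c2c1[C@@H](CO[Si](C(C)C)(C(C)C)C(C)C)[C@@H](c1ccc(OCOC)c(OCOC)c1)O2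
A3 | alternative 2 | syn aldol: protected shikimate ester of the 3-hydroxy-2-arylpropanoic acid with free C7a phenol, C7 methoxymethyl ether, C4 tert-butyl (E)-acrylate and ring A as bis(tert-butyl carbonate) | CC(C)(C)OC(=O)/C=C/c1ccc(OCOC)c(O)c1[C@@H](C(=O)O[C@@H]1CC(C(=O)OC(C)(C)C)=C[C@@H](OC(C)(C)O2)[C@H]12)[C@@H](O)c1ccc(OC(=O)OC(C)(C)C)c(OC(=O)OC(C)(C)C)c1
A4 | alternative 2 | fully protected target with ring A as bis(tert-butyl carbonate), cis-(2S,3R) | CC(C)(C)OC(=O)/C=C/c1ccc(OCOC)c2c1[C@@H](C(=O)O[C@@H]1CC(C(=O)OC(C)(C)C)=C[C@@H](OC(C)(C)O3)[C@H]13)[C@@H](c1ccc(OC(=O)OC(C)(C)C)c(OC(=O)OC(C)(C)C)c1)O2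
A5 | alternative 3 | aryl diazoacetate: protected shikimate ester of 2-diazo-2-{6-bromo-2-[3,4-bis(methoxymethoxy)benzyloxy]-3-(methoxymethoxy)phenyl}acetic acid | Brc1ccc(OCOC)c(OCc2ccc(OCOC)c(OCOC)c2)c1C(=[N+]=[N-])C(=O)O[C@@H]1CC(C(=O)OC(C)(C)C)=C[C@@H](OC(C)(C)O2)[C@H]12
A6 | alternative 3 | protected 4-bromo cis-(2S,3R)-dihydrobenzofuran shikimate ester (identical with 17) | Brc1ccc(OCOC)c2c1[C@@H](C(=O)O[C@@H]1CC(C(=O)OC(C)(C)C)=C[C@@H](OC(C)(C)O3)[C@H]13)[C@@H](c1ccc(OCOC)c(OCOC)c1)O2
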